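**Plan**

Locants: lactone ring O1, C2(=O), C3(CH3), C4(OH), C5; side chain C1'–C13' counted from C5.
Retrosynthesis: (a) the 4-O-[2-(trimethylsilyl)ethyl] ether is cleaved last; (b) ring bond O1–C5 and chain bond C1'–C2' are cut in one operation, giving dienoic acid 5 (C2–C5 plus C1') and alkenyl iodide 24 (C2'–C13' plus furan); (c) 24 is cut at C8'=C9' into iodo-enal 15 and tetrazolyl sulfone 23; (d) 5 is traced back to the six-membered enol lactone 4.
Enabling feature: C5 sits 1,5 to the carboxyl oxygen across the cis C3=C4 enol double bond, and its neighbour C1' is bonded to the sp2 carbon C2'; C5=C1' can therefore be the terminal double bond of a 2-oxy-1,3-diene (C3=C4–C5=C1') that accepts an alkenylpalladium at C1' and its own carboxylate at C5.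
Forward order: the dihydropyranone ring of 4 is built and then opened (a temporary ring that fixes carboxyl and vinyl cis on C3=C4); chain 24 is joined from three pieces; the furanone ring arises in step 15 together with the union of the two halves.
Stereochemistry: C10' from auxiliary-controlled allylation (step 9); C5 from the chiral palladium catalyst in step 15; 2'E from hydrozirconation–iodination, 6'E from syn-carbocupration, 8'E from Julia–Kocienski olefination.

Key step: step 15

Remark: the sense of induction of the palladium/tBu-PHOX catalyst on this new substrate class cannot be predicted with confidence; the ligand enantiomer that favours 5R is chosen by trial.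

**Route**

Step 1
Reactants: 1 methyl 2-methyl-3-oxobutanoate
Product: 3 4-hydroxy-3-methyl-5,6-dihydro-2H-pyran-2-one, via methyl 5-hydroxy-2-methyl-3-oxopentanoate 2 (not isolated)
Conditions: NaH, THF, 0 °C; n-BuLi, 0 °C; (CH2O)n, −20 °C → rt; 1 M NaOH (aq), rt; HCl to pH 2
Reagents that add atoms: paraformaldehyde (formaldehyde) C=O
Why: The γ-carbon of the β-keto ester dianion adds to formaldehyde (dianion aldol addition), and the δ-hydroxy β-keto ester 2 lactonizes under base to the six-membered enol lactone, which is released on acidification; no stereocenter is formed.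

Step 2
Reactants: 3 4-hydroxy-3-methyl-5,6-dihydro-2H-pyran-2-one
Product: 4 3-methyl-4-[2-(trimethylsilyl)ethoxy]-5,6-dihydro-2H-pyran-2-one
Conditions: 2-(trimethylsilyl)ethanol, PPh3, DIAD, THF, 0 °C → rt
Reagents that add atoms: 2-(trimethylsilyl)ethanol C[Si](C)(C)CCO
Why: Mitsunobu O-alkylation of the acidic enol (a vinylogous acid) with a primary alcohol should give the 4-alkoxy enol lactone, in which the ring holds the carboxyl carbon and C5 cis across C3=C4.

Step 3
Reactants: 4 3-methyl-4-[2-(trimethylsilyl)ethoxy]-5,6-dihydro-2H-pyran-2-one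
Product: 5 (2E)-2-methyl-3-[2-(trimethylsilyl)ethoxy]penta-2,4-dienoic acid
Conditions: KN(SiMe3)2 (1.1 equiv), THF, −78 → 0 °C; cold 0.5 M HCl to pH 3; used at once
Reagents that add atoms: none
Why: γ-Deprotonation at C5 gives the vinylogous enolate, which expels the ring carboxylate oxygen from C6 (E1cB ring-opening of a 5,6-dihydro-2-pyranone), so that carboxyl and the new vinyl group are left cis on the tetrasubstituted double bond (2E) as the former ring dictates.

Step 4
Reactants: 6 pent-3-yn-1-ol
Product: 7 5-bromopent-2-yne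
Conditions: CBr4, PPh3, CH2Cl2, 0 °C
Reagents that add atoms: carbon tetrabromide BrC(Br)(Br)Br
Why: The Appel reaction converts the primary alcohol into the bromide by SN2 displacement of the alkoxyphosphonium ion, and the internal alkyne is inert.

Step 5
Reactants: 7 5-bromopent-2-yne; 8 ethyl but-2-ynoate
Product: 11 ethyl (2E)-3-methyloct-2-en-6-ynoate, via pent-3-yn-1-ylmagnesium bromide 9 (not isolated), via pent-3-yn-1-ylcopper 10 (not isolated)
Conditions: Mg, THF, rt; CuBr·SMe2 (1.0 equiv), THF/Me2S, −78 °C; 8, −78 °C; aq NH4Cl at −78 °C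
Reagents that add atoms: none
Why: syn-Carbocupration of the ynoate (organocopper conjugate addition) at low temperature places the alkyl group and copper cis, and protonation with retention gives the (E)-3-methyl-2-enoate, the cold quench preventing equilibration of the alkenylcopper through its allenoate form.

Step 6
Reactants: 11 ethyl (2E)-3-methyloct-2-en-6-ynoate
Product: 12 (2E)-3-methyloct-2-en-6-yn-1-ol
Conditions: i-Bu2AlH (2.2 equiv), CH2Cl2, −78 → 0 °C; aqueous potassium sodium tartrate
Reagents that add atoms: none
Why: 1,2-Reduction of the α,β-unsaturated ester by the aluminium hydride gives the allylic alcohol without touching the alkyne or the double-bond geometry.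

Step 7
Reactants: 12 (2E)-3-methyloct-2-en-6-yn-1-ol
Product: 14 (2E,6E)-7-iodo-3-methylocta-2,6-dien-1-ol, via C7,O-bis(chlorozirconocene) adduct 13 (not isolated)
Conditions: Cp2Zr(H)Cl (3.2 equiv), THF, rt then 50 °C; I2, THF, 0 °C; water
Reagents that add atoms: iodine II
Why: Hydrozirconation adds H and Zr syn across the 2-alkyne, excess reagent equilibrates the regioisomers toward zirconium on the less hindered methyl-bearing carbon C7, and iodinolysis with retention gives the (6E)-7-iodoalkene, the hydroxyl group consuming one equivalent of reagent and the trisubstituted alkene remaining inert.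

Step 8
Reactants: 14 (2E,6E)-7-iodo-3-methylocta-2,6-dien-1-ol
Product: 15 (2E,6E)-7-iodo-3-methylocta-2,6-dienal
Conditions: MnO2 (activated, excess), CH2Cl2, rt
Reagents that add atoms: none
Why: MnO2 oxidizes the allylic alcohol chemoselectively to the enal under neutral conditions that leave the alkenyl iodide and both double-bond geometries intact.

Step 9
Reactants: 16 (4R)-4-benzyl-3-propanoyl-1,3-oxazolidin-2-one
Product: 17 (4R)-4-benzyl-3-[(2S)-2-methylpent-4-enoyl]-1,3-oxazolidin-2-one
Conditions: NaN(SiMe3)2, THF, −78 °C; allyl iodide, −78 → −40 °C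
Reagents that add atoms: allyl iodide C=CCI
Why: In this Evans alkylation the chelated (Z)-sodium enolate is allylated on the face opposite the benzyl group of the auxiliary, which sets the (2S) methyl-bearing stereocenter (later C10').

Step 10
Reactants: 17 (4R)-4-benzyl-3-[(2S)-2-methylpent-4-enoyl]-1,3-oxazolidin-2-one
Product: 18 (2S)-2-methylpent-4-en-1-ol
Conditions: LiBH4, H2O (1 equiv), Et2O, 0 °C
Reagents that add atoms: none
Why: Reductive cleavage of the N-acyloxazolidinone by borohydride gives the primary alcohol and the recoverable auxiliary without epimerizing the α-stereocenter.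

Step 11
Reactants: 18 (2S)-2-methylpent-4-en-1-ol
Product: 19 5-{[(2S)-2-methylpent-4-en-1-yl]sulfanyl}-1-phenyl-1H-tetrazole
Conditions: 1-phenyl-1H-tetrazole-5-thiol, PPh3, DIAD, THF, 0 °C → rt
Reagents that add atoms: 1-phenyl-1H-tetrazole-5-thiol Sc1nnnn1-c1ccccc1
Why: Mitsunobu thioetherification displaces the activated primary hydroxyl with the acidic heteroaryl thiol, and the stereocenter, one carbon away, is not involved.

Step 12
Reactants: 19 5-{[(2S)-2-methylpent-4-en-1-yl]sulfanyl}-1-phenyl-1H-tetrazole
Product: 20 5-{[(2S)-2-methylpent-4-en-1-yl]sulfonyl}-1-phenyl-1H-tetrazole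
Conditions: (NH4)6Mo7O24·4H2O (10 mol %), 30% H2O2, EtOH, 0 °C → rt
Reagents that add atoms: hydrogen peroxide OO
Why: Molybdate-catalyzed peroxide oxidation takes the sulfide to the sulfone without epoxidizing the terminal alkene, and it is placed before the oxidation-sensitive furan is introduced.

Step 13
Reactants: 20 5-{[(2S)-2-methylpent-4-en-1-yl]sulfonyl}-1-phenyl-1H-tetrazole; 21 3-bromofuran
Product: 23 5-{[(2S)-5-(furan-3-yl)-2-methylpentyl]sulfonyl}-1-phenyl-1H-tetrazole, via B-alkyl-9-BBN adduct 22 (not isolated)
Conditions: 9-BBN (0.5 M in THF), THF, 0 °C → rt; then 21, Pd(dppf)Cl2 (5 mol %), K3PO4 (3 M aq), DMF, rt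
Reagents that add atoms: none
Why: Anti-Markovnikov hydroboration of the terminal alkene followed by B-alkyl Suzuki–Miyaura coupling with the heteroaryl bromide forms the C13'–furan C3 bond, the mild phosphate base at room temperature being chosen to spare the sulfone.

Step 14
Reactants: 23 5-{[(2S)-5-(furan-3-yl)-2-methylpentyl]sulfonyl}-1-phenyl-1H-tetrazole; 15 (2E,6E)-7-iodo-3-methylocta-2,6-dienal
Product: 24 3-[(4S,5E,7E,11E)-12-iodo-4,8-dimethyltrideca-5,7,11-trien-1-yl]furan
Conditions: KN(SiMe3)2, DME, −60 °C; then 15, −60 °C → rt; aq NH4Cl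
Reagents that add atoms: none
Why: In this Julia–Kocienski olefination the metalated tetrazolyl sulfone adds to the enal and Smiles rearrangement with loss of SO2 and the tetrazolate gives the C8'=C9' double bond, for which the potassium counterion in DME should favour E, while the alkenyl iodide and the stereocenter β to sulfur are untouched.

Step 15
Reactants: 5 (2E)-2-methyl-3-[2-(trimethylsilyl)ethoxy]penta-2,4-dienoic acid; 24 3-[(4S,5E,7E,11E)-12-iodo-4,8-dimethyltrideca-5,7,11-trien-1-yl]furan
Product: 25 (5R)-5-[(2E,6E,8E,10S)-13-(furan-3-yl)-2,6,10-trimethyltrideca-2,6,8-trien-1-yl]-3-methyl-4-[2-(trimethylsilyl)ethoxy]furan-2(5H)-one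
Conditions: 5 (1.3 equiv), Pd2(dba)3 (2.5 mol %), tBu-PHOX (6 mol %; enantiomer chosen for the 5R configuration), Ag2CO3 (1.0 equiv), 1,4-dioxane, 45 °C, dark
Reagents that add atoms: none
Why: Proposed new method: zerovalent palladium adds oxidatively to the alkenyl iodide 24, Ag2CO3 removes iodide and turns 5 into its carboxylate, and the alkenylpalladium inserts the terminal C5=C1' double bond of the 2-oxy-1,3-diene with C2' going to C1', which leaves palladium on C5 as an η3-allyl over C5–C4–C3 that is captured at C5 by the cis carboxylate oxygen O1 with release of zerovalent palladium (the reverse order, anti attack of the carboxylate on the palladium-bound alkene followed by C–C reductive elimination, joins the same atoms). The closest known reaction types are the palladium-catalyzed heteroannulation of 1,3-dienes, the asymmetric Heck insertion/η3-allyl capture cascade and the coupling–cyclization of 2,3-allenoic acids with alkenyl halides to butenolides; a 3-alkoxy-2,4-dienoic acid has not been used in any of them. The furanone ring (O1, C2, C3, C4, C5) closes by O1–C5 bond formation in a 5-exo-trig mode with respect to the C5=C1' bond, which is possible only because the ring of 4 left carboxyl and vinyl cis on C3=C4. The C5 stereocenter is controlled by the chiral P,N ligand on palladium, which selects the face of the C5=C1' bond that is carbometalated or attacked, and C10' is too remote to interfere. The step needs C–C formation at C1' and C–O formation at C5 rather than β-hydride loss to a triene (secured by the fast five-membered capture and the halide-free cationic palladium; attack at the other allyl terminus C3 would give a three-membered ring), and reaction with the terminal diene of 5 rather than with the internal diene or furan of 24 (secured by the accessibility of the monosubstituted vinyl group and by the E geometry of 24, which holds palladium away from its own chain).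

Step 16
Reactants: 25 (5R)-5-[(2E,6E,8E,10S)-13-(furan-3-yl)-2,6,10-trimethyltrideca-2,6,8-trien-1-yl]-3-methyl-4-[2-(trimethylsilyl)ethoxy]furan-2(5H)-one
Product: 26 (5R)-5-[(2E,6E,8E,10S)-13-(furan-3-yl)-2,6,10-trimethyltrideca-2,6,8-trien-1-yl]-4-hydroxy-3-methylfuran-2(5H)-one
Conditions: Bu4NF (1 M in THF, 2 equiv), THF, 0 °C; cold 0.5 M HCl to pH 3
Reagents that add atoms: none
Why: Fluoride attacks silicon and the 2-silylethyl group fragments to ethene, fluorotrimethylsilane and the tetronate anion (a leaving group comparable to a carboxylate, as in the cleavage of 2-(trimethylsilyl)ethyl esters), and the anion formed resists deprotonation at C5 until it is protonated on work-up.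

**Compound list**

1 | methyl 2-methyl-3-oxobutanoate | CC(=O)C(C)C(=O)OC | starting material
2 | methyl 5-hydroxy-2-methyl-3-oxopentanoate | COC(=O)C(C)C(=O)CCO | intermediate
3 | 4-hydroxy-3-methyl-5,6-dihydro-2H-pyran-2-one | CC1=C(O)CCOC1=O | intermediate
4 | 3-methyl-4-[2-(trimethylsilyl)ethoxy]-5,6-dihydro-2H-pyran-2-one | CC1=C(OCC[Si](C)(C)C)CCOC1=O | intermediate
5 | (2E)-2-methyl-3-[2-(trimethylsilyl)ethoxy]penta-2,4-dienoic acid | C=C/C(OCC[Si](C)(C)C)=C(/C)C(=O)O | intermediate
6 | pent-3-yn-1-ol | CC#CCCO | starting material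
7 | 5-bromopent-2-yne | CC#CCCBr | intermediate
8 | ethyl but-2-ynoate | CC#CC(=O)OCC | starting material
9 | pent-3-yn-1-ylmagnesium bromide | CC#CCC[Mg]Br | intermediate
10 | pent-3-yn-1-ylcopper (as its MgBr2 complex) | CC#CCC[Cu] | intermediate
11 | ethyl (2E)-3-methyloct-2-en-6-ynoate | CC#CCC/C(C)=C/C(=O)OCC | intermediate
12 | (2E)-3-methyloct-2-en-6-yn-1-ol | CC#CCC/C(C)=C/CO | intermediate
13 | C7,O-bis(chlorozirconocene) adduct of (2E,6E)-3-methylocta-2,6-dien-1-ol (Cp2Zr(Cl) on C7 and on oxygen) | C/C(=C\CC/C(C)=C/CO[Zr](Cl)(C1C=CC=C1)C1C=CC=C1)[Zr](Cl)(C1C=CC=C1)C1C=CC=C1 | intermediate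
14 | (2E,6E)-7-iodo-3-methylocta-2,6-dien-1-ol | C/C(I)=C\CC/C(C)=C/CO | intermediate
15 | (2E,6E)-7-iodo-3-methylocta-2,6-dienal | C/C(I)=C\CC/C(C)=C/C=O | intermediate
16 | (4R)-4-benzyl-3-propanoyl-1,3-oxazolidin-2-one | CCC(=O)N1[C@H](Cc2ccccc2)COC1=O | starting material
17 | (4R)-4-benzyl-3-[(2S)-2-methylpent-4-enoyl]-1,3-oxazolidin-2-one | C=CC[C@H](C)C(=O)N1[C@H](Cc2ccccc2)COC1=O | intermediate
18 | (2S)-2-methylpent-4-en-1-ol | C=CC[C@H](C)CO | intermediate
19 | 5-{[(2S)-2-methylpent-4-en-1-yl]sulfanyl}-1-phenyl-1H-tetrazole | C=CC[C@H](C)CSc1nnnn1-c1ccccc1 | intermediate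
20 | 5-{[(2S)-2-methylpent-4-en-1-yl]sulfonyl}-1-phenyl-1H-tetrazole | C=CC[C@H](C)CS(=O)(=O)c1nnnn1-c1ccccc1 | intermediate
21 | 3-bromofuran | Brc1ccoc1 | starting material
22 | 9-[(4S)-4-methyl-5-(1-phenyl-1H-tetrazol-5-ylsulfonyl)pentyl]-9-borabicyclo[3.3.1]nonane | C[C@@H](CCCB1C2CCCC1CCC2)CS(=O)(=O)c1nnnn1-c1ccccc1 | intermediate
23 | 5-{[(2S)-5-(furan-3-yl)-2-methylpentyl]sulfonyl}-1-phenyl-1H-tetrazole | C[C@@H](CCCc1ccoc1)CS(=O)(=O)c1nnnn1-c1ccccc1 | intermediate
24 | 3-[(4S,5E,7E,11E)-12-iodo-4,8-dimethyltrideca-5,7,11-trien-1-yl]furan | I/C(C)=C/CC/C(C)=C/C=C/[C@@H](C)CCCc1ccoc1 | intermediate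
25 | (5R)-5-[(2E,6E,8E,10S)-13-(furan-3-yl)-2,6,10-trimethyltrideca-2,6,8-trien-1-yl]-3-methyl-4-[2-(trimethylsilyl)ethoxy]furan-2(5H)-one | CC1=C(OCC[Si](C)(C)C)[C@@H](C/C(C)=C/CC/C(C)=C/C=C/[C@@H](C)CCCc2ccoc2)OC1=O | intermediate
26 | (5R)-5-[(2E,6E,8E,10S)-13-(furan-3-yl)-2,6,10-trimethyltrideca-2,6,8-trien-1-yl]-4-hydroxy-3-methylfuran-2(5H)-one | CC1=C(O)[C@@H](C/C(C)=C/CC/C(C)=C/C=C/[C@@H](C)CCCc2ccoc2)OC1=O | target

**Summary**

Total step count: 16 (branches 1–3, 4–8 and 9–13, then 14–16).
Longest linear sequence: 8 steps (4–8 or 9–13, then 14, 15, 16).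

Steps most likely to fail:

Step 15. After the insertion, β-hydride loss to a conjugated triene may outrun C–O bond formation, and the catalyst may discriminate the faces of C5=C1' poorly, which would give C5 epimers that the remote C10' center makes hard to separate. The fallback makes the two bonds one after the other with known reactions, setting out from 5 and 24 and coming back at 25. Acid 5 is cyclized by catalytic enantioselective iodolactonization (N-iodosuccinimide, chiral bifunctional aminourea catalyst, toluene, low temperature; 5-exo attack of the carboxylate on the iodonium ion of C5=C1') to (5S)-5-(iodomethyl)-3-methyl-4-[2-(trimethylsilyl)ethoxy]furan-2(5H)-one F1, whose enantiomers can still be separated on a chiral phase at this small stage if needed. F1 and 24 are then joined at C1'–C2' by nickel-catalyzed reductive cross-electrophile coupling (NiBr2·glyme, 4,4'-di-tert-butyl-2,2'-bipyridine, Zn, DMA, rt), in which the primary radical from F1 is taken up by the alkenylnickel from 24 without touching C5, to give 25.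

Step 14. The olefination may lose E selectivity at C8'=C9', and the base may degrade the enal by γ-deprotonation. The fallback reverses the polarity of the olefination, setting out from 14, 18 and 21 and coming back at 24. Alcohol 14 is converted (CBr4, PPh3) into (2E,6E)-1-bromo-7-iodo-3-methylocta-2,6-diene F2 and then by Michaelis–Arbuzov reaction with P(OEt)3 into diethyl [(2E,6E)-7-iodo-3-methylocta-2,6-dien-1-yl]phosphonate F3. Alcohol 18 is hydroborated with excess 9-BBN to the C,O-bis(9-borabicyclo[3.3.1]nonan-9-yl) adduct F4 (not isolated), which is coupled with 21 (Pd(dppf)Cl2, aqueous K3PO4) to (2S)-5-(furan-3-yl)-2-methylpentan-1-ol F5; Dess–Martin oxidation (NaHCO3 buffer) gives (2S)-5-(furan-3-yl)-2-methylpentanal F6. Horner–Wadsworth–Emmons reaction of F6 with lithiated F3 (LiN(SiMe3)2, THF/DMPU, −78 °C) should give the E diene 24.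

Step 16. Fluoride may epimerize C5 by deprotonation before the silylethyl group fragments, or the fragmentation of the vinylogous ester may stall. The fallback changes the protecting group and the cleavage mechanism, setting out from 3 and coming back at 26. Enol 3 is O-methylated (Me2SO4, K2CO3, acetone) to 4-methoxy-3-methyl-5,6-dihydro-2H-pyran-2-one F7, which is opened as in step 3 to (2E)-3-methoxy-2-methylpenta-2,4-dienoic acid F8. F8 is coupled with 24 as in step 15 to (5R)-5-[(2E,6E,8E,10S)-13-(furan-3-yl)-2,6,10-trimethyltrideca-2,6,8-trien-1-yl]-4-methoxy-3-methylfuran-2(5H)-one F9. SN2 demethylation at the O-methyl carbon with the weakly basic thiolate LiSPr (HMPA, rt), then acidification, gives 26.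

Further compounds
F1 | step 15 | (5S)-5-(iodomethyl)-3-methyl-4-[2-(trimethylsilyl)ethoxy]furan-2(5H)-one | CC1=C(OCC[Si](C)(C)C)[C@@H](CI)OC1=O
F2 | step 14 | (2E,6E)-1-bromo-7-iodo-3-methylocta-2,6-diene | C/C(I)=C\CC/C(C)=C/CBr
F3 | step 14 | diethyl [(2E,6E)-7-iodo-3-methylocta-2,6-dien-1-yl]phosphonate | C/C(I)=C\CC/C(C)=C/CP(=O)(OCC)OCC
F4 | step 14 | C,O-bis(9-borabicyclo[3.3.1]nonan-9-yl) adduct of (2S)-2-methylpentane-1,5-diyl (boron on C5 and on O1) | C[C@@H](CCCB1C2CCCC1CCC2)COB1C2CCCC1CCC2
F5 | step 14 | (2S)-5-(furan-3-yl)-2-methylpentan-1-ol | C[C@@H](CCCc1ccoc1)CO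
F6 | step 14 | (2S)-5-(furan-3-yl)-2-methylpentanal | C[C@@H](CCCc1ccoc1)C=O
F7 | step 16 | 4-methoxy-3-methyl-5,6-dihydro-2H-pyran-2-one | CC1=C(OC)CCOC1=O
F8 | step 16 | (2E)-3-methoxy-2-methylpenta-2,4-dienoic acid | C=C/C(OC)=C(/C)C(=O)O
F9 | step 16 | (5R)-5-[(2E,6E,8E,10S)-13-(furan-3-yl)-2,6,10-trimethyltrideca-2,6,8-trien-1-yl]-4-methoxy-3-methylfuran-2(5H)-one | CC1=C(OC)[C@@H](C/C(C)=C/CC/C(C)=C/C=C/[C@@H](C)CCCc2ccoc2)OC1=O
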